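**Retrosynthetic overview**
- The butenolide is made last, from a 3-substituted furan (singlet oxygen, then NaBH4); the CH2OH comes from a methyl ester.
- Key disconnection: the sp2–sp3 bond between the vinyl CH of the methyl-bearing alkene and the next CH2. An (E)-alkenyl iodide (C15, ring half) is joined to a primary alkyl bromide (C10, furan half) by nickel-catalysed reductive radical cross-coupling, with the free carbinol, the ester and the furan in place.
- Alkenyl iodide ⇐ Zr-catalysed carboalumination/iodination of a terminal alkyne ⇐ Negishi coupling of 2,6,6-trimethylcyclohexenyl triflate with butynylzinc.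
- Alkyl bromide ⇐ cross-metathesis of (S)-1-(furan-3-yl)but-3-en-1-ol (Brown allylation sets the only stereocentre) with methyl 2-(2-bromoethyl)acrylate from α-methylene-γ-butyrolactone.
- Ring order: the cyclohexene is bought (2-methylcyclohexanone) and only methylated, the furan is bought, the butenolide is formed last.

Assumption: the carbinol centre is S and both chain alkenes are E, as in the SMILES; racemic 2-methylcyclohexanone is used because its stereocentre is erased in step 2.

**Step 1**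
Reactants: 1 2-methylcyclohexanone
Product: 5 2,2,6-trimethylcyclohexanone (racemic), via lithium 6-methylcyclohexenolate 2 (not isolated), via 2,6-dimethylcyclohexanone 3 (not isolated), via lithium 2,6-dimethylcyclohexenolate 4 (not isolated)
Conditions: LiN(i-Pr)2 (1.05 equiv), THF, −78 °C; MeI; then LiN(i-Pr)2 (1.1 equiv), −78 → 0 °C; MeI, 0 → 23 °C
Reagents that add atoms: iodomethane, CI
Why: Two successive enolate alkylations converge on 5, because the first base charge removes the less hindered α-H, the second can only remove a methine α-H, and any 2,2-dimethyl isomer from enolate equilibration is methylated at C6 to the same ketone.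

**Step 2**
Reactants: 5 2,2,6-trimethylcyclohexanone
Product: 7 2,6,6-trimethylcyclohex-1-en-1-yl trifluoromethanesulfonate, via lithium 2,6,6-trimethylcyclohexenolate 6 (not isolated)
Conditions: LiN(i-Pr)2, THF, −78 → 0 °C; PhNTf2, 0 → 23 °C
Reagents that add atoms: N-phenylbis(trifluoromethanesulfonimide), O=S(=O)(N(c1ccccc1)S(=O)(=O)C(F)(F)F)C(F)(F)F
Why: Enol triflate formation by O-sulfonylation of the only enolate that can form (the other α-carbon is quaternary), which also removes the stereocentre of 5.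

**Step 3**
Reactants: 7 2,6,6-trimethylcyclohex-1-en-1-yl trifluoromethanesulfonate; 8 4-bromobut-1-yne
Product: 10 2-(but-3-yn-1-yl)-1,3,3-trimethylcyclohex-1-ene, via bromo(but-3-yn-1-yl)zinc 9 (not isolated)
Conditions: 8, Zn dust, LiCl, THF, 25 °C; then 7, Pd(OAc)2 (3 mol %), SPhos (6 mol %), THF, 40 °C
Reagents that add atoms: none
Why: Negishi sp2–sp3 coupling, in which the alkylzinc halide is too weakly basic to metalate the alkyne C–H quickly and the bulky biarylphosphine lets palladium insert into the hindered triflate.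

**Step 4**
Reactants: 10 2-(but-3-yn-1-yl)-1,3,3-trimethylcyclohex-1-ene
Product: 12 2-[(3E)-4-iodo-3-methylbut-3-en-1-yl]-1,3,3-trimethylcyclohex-1-ene, via alkenylalane 11 (not isolated)
Conditions: AlMe3 (2.5 equiv), Cp2ZrCl2 (0.25 equiv), CH2Cl2, 0 → 23 °C; then I2, THF, −30 → 0 °C
Reagents that add atoms: trimethylaluminium, C[Al](C)C; iodine, II
Why: Negishi zirconium-catalysed carboalumination adds Me and Al syn across the terminal alkyne with methyl on the internal carbon, and iodinolysis with retention fixes the E trisubstituted alkene while the tetrasubstituted ring alkene is inert.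

**Step 5**
Reactants: 13 furan-3-carbaldehyde
Product: 15 (1S)-1-(furan-3-yl)but-3-en-1-ol, via borinate ester 14 (not isolated)
Conditions: (−)-Ipc2BOMe, CH2=CHCH2MgBr, Et2O, 0 → 23 °C; then 13, −78 °C; then NaOH, H2O2, 0 → 23 °C
Reagents that add atoms: allylmagnesium bromide, C=CC[Mg]Br
Why: Brown asymmetric allylboration, in which (−)-Ipc2B(allyl) delivers allyl through a chair six-membered transition state to the Si face of the aldehyde and so sets the carbinol centre as S (by analogy with benzaldehyde, which gives (S)-1-phenylbut-3-en-1-ol; usually at least 90% ee).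

**Step 6**
Reactants: 16 3-methylideneoxolan-2-one (α-methylene-γ-butyrolactone)
Product: 18 methyl 4-bromo-2-methylidenebutanoate, via dibromo ester 17 (not isolated)
Conditions: HBr (gas), MeOH, 0 → 23 °C; then Et3N, CH2Cl2, 0 °C
Reagents that add atoms: hydrogen bromide, Br; methanol, CO
Why: Acid-mediated alkyl–oxygen cleavage of the lactone by bromide with Fischer esterification (as in the classical γ-butyrolactone to 4-bromobutanoate conversion), after which Et3N reverses only the HBr conjugate addition to the acrylate by E1cB dehydrobromination.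

**Step 7**
Reactants: 15 (1S)-1-(furan-3-yl)but-3-en-1-ol; 18 methyl 4-bromo-2-methylidenebutanoate
Product: 19 methyl (2E,5S)-2-(2-bromoethyl)-5-(furan-3-yl)-5-hydroxypent-2-enoate
Conditions: RuCl2(H2IMes)(=CH–C6H4-2-O-i-Pr) (second-generation Hoveyda–Grubbs catalyst, 5 mol %), 18 (3 equiv), 2,6-dichloro-1,4-benzoquinone (10 mol %), CH2Cl2, 40 °C
Reagents that add atoms: none
Why: Olefin cross-metathesis of a terminal alkene with a 1,1-disubstituted acrylate that cannot homodimerise, where thermodynamic control puts the ester trans to the new CH2 substituent (E, as with methacrylates) and the carbinol centre is untouched.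

**Step 8 (key step)**
Reactants: 12 2-[(3E)-4-iodo-3-methylbut-3-en-1-yl]-1,3,3-trimethylcyclohex-1-ene; 19 methyl (2E,5S)-2-(2-bromoethyl)-5-(furan-3-yl)-5-hydroxypent-2-enoate
Product: 20 methyl (2E,5S)-5-(furan-3-yl)-5-hydroxy-2-[(3E)-4-methyl-6-(2,6,6-trimethylcyclohex-1-en-1-yl)hex-3-en-1-yl]pent-2-enoate
Conditions: NiBr2(dme) (10 mol %), 4,4′-di-tert-butyl-2,2′-bipyridine (10 mol %), NaI (0.5 equiv), Zn dust (2.5 equiv), 19 (1.5 equiv), DMA, 25 °C
Reagents that add atoms: none
Why: Nickel-catalysed reductive cross-electrophile coupling, in which zerovalent nickel inserts into the alkenyl C–I bond with retention, monovalent nickel turns the primary bromide into a carbon radical that the alkenylnickel captures, and reductive elimination from trivalent nickel forms the C(sp2)–C(sp3) bond; the free OH, ester and furan are tolerated, the trisubstituted enoate is a poor radical acceptor, and both alkene geometries and the stereocentre are carried through.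

**Step 9**
Reactants: 20 methyl (2E,5S)-5-(furan-3-yl)-5-hydroxy-2-[(3E)-4-methyl-6-(2,6,6-trimethylcyclohex-1-en-1-yl)hex-3-en-1-yl]pent-2-enoate
Product: 21 (2E,5S)-5-(furan-3-yl)-2-[(3E)-4-methyl-6-(2,6,6-trimethylcyclohex-1-en-1-yl)hex-3-en-1-yl]pent-2-ene-1,5-diol
Conditions: i-Bu2AlH (3.5 equiv), CH2Cl2, −78 °C; aqueous potassium sodium tartrate
Reagents that add atoms: none
Why: 1,2-Reduction of the conjugated ester by i-Bu2AlH gives the allylic alcohol without touching the alkenes, the furan or the stereocentre.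

**Step 10**
Reactants: 21 (2E,5S)-5-(furan-3-yl)-2-[(3E)-4-methyl-6-(2,6,6-trimethylcyclohex-1-en-1-yl)hex-3-en-1-yl]pent-2-ene-1,5-diol
Product: 24 4-[(1S,3E,7E)-1-hydroxy-4-(hydroxymethyl)-8-methyl-10-(2,6,6-trimethylcyclohex-1-en-1-yl)deca-3,7-dien-1-yl]furan-2(5H)-one (target), via furan endoperoxide 22 (not isolated), via 5-hydroxybutenolide 23 (not isolated)
Conditions: O2, visible light, tetraphenylporphyrin (cat.), i-Pr2NEt, CH2Cl2, −78 °C; then NaBH4, MeOH, −78 → 0 °C; then 1 M HCl to pH 3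
Reagents that add atoms: dioxygen, O=O
Why: [4+2] cycloaddition of singlet oxygen to the furan (faster at −78 °C than the ene reaction of the alkenes, as in manoalide-type endgames), base-induced Kornblum–DeLaMare fragmentation at the less hindered C–H to the 4-substituted 5-hydroxybutenolide, then NaBH4 reduction of its aldehyde tautomer and relactonisation give the butenolide without touching the carbinol centre.

**Compound list**
1 | 2-methylcyclohexanone (racemic) | CC1CCCCC1=O | starting material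
2 | lithium 6-methylcyclohex-1-en-1-olate (racemic) | [Li+].[O-]C1=CCCCC1C | intermediate (not isolated)
3 | 2,6-dimethylcyclohexanone (cis/trans mixture) | CC1CCCC(C)C1=O | intermediate (not isolated)
4 | lithium 2,6-dimethylcyclohex-1-en-1-olate (racemic) | [Li+].[O-]C1=C(C)CCCC1C | intermediate (not isolated)
5 | 2,2,6-trimethylcyclohexanone (racemic) | CC1CCCC(C)(C)C1=O | intermediate
6 | lithium 2,6,6-trimethylcyclohex-1-en-1-olate | [Li+].[O-]C1=C(C)CCCC1(C)C | intermediate (not isolated)
7 | 2,6,6-trimethylcyclohex-1-en-1-yl trifluoromethanesulfonate | CC1=C(OS(=O)(=O)C(F)(F)F)C(C)(C)CCC1 | intermediate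
8 | 4-bromobut-1-yne | BrCCC#C | starting material
9 | bromo(but-3-yn-1-yl)zinc | Br[Zn]CCC#C | intermediate (not isolated)
10 | 2-(but-3-yn-1-yl)-1,3,3-trimethylcyclohex-1-ene | CC1=C(CCC#C)C(C)(C)CCC1 | intermediate
11 | dimethyl[(1E)-2-methyl-4-(2,6,6-trimethylcyclohex-1-en-1-yl)but-1-en-1-yl]alumane | CC1=C(CC/C(C)=C/[Al](C)C)C(C)(C)CCC1 | intermediate (not isolated)
12 | 2-[(3E)-4-iodo-3-methylbut-3-en-1-yl]-1,3,3-trimethylcyclohex-1-ene | CC1=C(CC/C(C)=C/I)C(C)(C)CCC1 | intermediate
13 | furan-3-carbaldehyde | O=Cc1ccoc1 | starting material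
14 | (1S)-1-(furan-3-yl)but-3-en-1-yl bis[(1R,2S,3R,5R)-2,6,6-trimethylbicyclo[3.1.1]heptan-3-yl]borinate | C=CC[C@H](OB([C@@H]1C[C@@H]2C[C@H]([C@H]1C)C2(C)C)[C@@H]1C[C@@H]2C[C@H]([C@H]1C)C2(C)C)c1ccoc1 | intermediate (not isolated)
15 | (1S)-1-(furan-3-yl)but-3-en-1-ol | C=CC[C@H](O)c1ccoc1 | intermediate
16 | 3-methylideneoxolan-2-one | C=C1CCOC1=O | starting material
17 | methyl 4-bromo-2-(bromomethyl)butanoate (racemic) | COC(=O)C(CBr)CCBr | intermediate (not isolated)
18 | methyl 4-bromo-2-methylidenebutanoate | C=C(CCBr)C(=O)OC | intermediate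
19 | methyl (2E,5S)-2-(2-bromoethyl)-5-(furan-3-yl)-5-hydroxypent-2-enoate | COC(=O)/C(CCBr)=C/C[C@H](O)c1ccoc1 | intermediate
20 | methyl (2E,5S)-5-(furan-3-yl)-5-hydroxy-2-[(3E)-4-methyl-6-(2,6,6-trimethylcyclohex-1-en-1-yl)hex-3-en-1-yl]pent-2-enoate | CC1=C(CC/C(C)=C/CC/C(=C\C[C@H](O)c2ccoc2)C(=O)OC)C(C)(C)CCC1 | intermediate
21 | (2E,5S)-5-(furan-3-yl)-2-[(3E)-4-methyl-6-(2,6,6-trimethylcyclohex-1-en-1-yl)hex-3-en-1-yl]pent-2-ene-1,5-diol | CC1=C(CC/C(C)=C/CC/C(=C\C[C@H](O)c2ccoc2)CO)C(C)(C)CCC1 | intermediate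
22 | furan endoperoxide of 21 (5-substituted 2,3,7-trioxabicyclo[2.2.1]hept-5-ene, bridgehead isomers) | CC1=C(CC/C(C)=C/CC/C(=C\C[C@H](O)C2=CC3OOC2O3)CO)C(C)(C)CCC1 | intermediate (not isolated)
23 | 5-hydroxy-4-[(1S,3E,7E)-1-hydroxy-4-(hydroxymethyl)-8-methyl-10-(2,6,6-trimethylcyclohex-1-en-1-yl)deca-3,7-dien-1-yl]furan-2(5H)-one (epimers at the hemiacetal carbon) | CC1=C(CC/C(C)=C/CC/C(=C\C[C@H](O)C2=CC(=O)OC2O)CO)C(C)(C)CCC1 | intermediate (not isolated)
24 | 4-[(1S,3E,7E)-1-hydroxy-4-(hydroxymethyl)-8-methyl-10-(2,6,6-trimethylcyclohex-1-en-1-yl)deca-3,7-dien-1-yl]furan-2(5H)-one | CC1=C(CC/C(C)=C/CC/C(=C\C[C@H](O)C2=CC(=O)OC2)CO)C(C)(C)CCC1 | target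

**Step count and risks**
Total: 10 steps. Longest linear sequence: 7 steps (1, 2, 3, 4, 8, 9, 10).

Step 8 is the most likely to fail, through homodimerisation of either partner or simple reduction of the bromide. The fallback sets out from 12 and 19 and keeps the radical C–C formation, but uses an organometallic and an electrophile instead of two electrophiles. Silylation of 19 (Me3SiCl, Et3N) gives methyl (2E,5S)-2-(2-bromoethyl)-5-(furan-3-yl)-5-[(trimethylsilyl)oxy]pent-2-enoate F1. Iodine–magnesium exchange on 12 (i-PrMgCl·LiCl, THF, 25 °C) gives chloro[(1E)-2-methyl-4-(2,6,6-trimethylcyclohex-1-en-1-yl)but-1-en-1-yl]magnesium F2. Slow addition of F2 to F1 with Fe(acac)3 (5 mol %) and TMEDA in THF at 0 °C (iron-catalysed Kumada coupling through the same primary alkyl radical) gives methyl (2E,5S)-5-(furan-3-yl)-2-[(3E)-4-methyl-6-(2,6,6-trimethylcyclohex-1-en-1-yl)hex-3-en-1-yl]-5-[(trimethylsilyl)oxy]pent-2-enoate F3. Citric acid work-up removes the silyl group and the route is rejoined at 20.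

Step 7 may stall because the α-substituted acrylate is a sluggish metathesis partner. The fallback sets out from 12 and 15, moves the olefination behind the radical coupling and uses a Horner–Wadsworth–Emmons reaction instead of metathesis.
- 3-Bromooxolan-2-one and P(OMe)3 (Arbuzov, 110 °C) give dimethyl (2-oxooxolan-3-yl)phosphonate F4, and HBr in MeOH opens it to methyl 4-bromo-2-(dimethoxyphosphoryl)butanoate F5.
- The nickel coupling of step 8, run on F5 and 12, gives methyl (5E)-2-(dimethoxyphosphoryl)-6-methyl-8-(2,6,6-trimethylcyclohex-1-en-1-yl)oct-5-enoate F6.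
- In parallel 15 is silylated (t-BuMe2SiCl, imidazole) to tert-butyl{[(1S)-1-(furan-3-yl)but-3-en-1-yl]oxy}dimethylsilane F7 and cleaved (OsO4 cat., NaIO4, 2,6-lutidine) to (3S)-3-[(tert-butyldimethylsilyl)oxy]-3-(furan-3-yl)propanal F8.
- Olefination of F8 with F6 (LiCl, DBU, MeCN; the E isomer is expected to predominate and the Z isomer is removed by chromatography) gives methyl (2E,5S)-5-[(tert-butyldimethylsilyl)oxy]-5-(furan-3-yl)-2-[(3E)-4-methyl-6-(2,6,6-trimethylcyclohex-1-en-1-yl)hex-3-en-1-yl]pent-2-enoate F9, and Bu4NF returns the route to 20.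

Step 3 may fail if the zinc reagent 9 or the palladium catalyst attacks the free alkyne C–H. The fallback sets out from 7 and builds the alkyne from a ketone instead of carrying it through the coupling. Fe(acac)3-catalysed coupling of 7 with but-3-en-1-ylmagnesium bromide (THF/NMP, −20 °C) gives 2-(but-3-en-1-yl)-1,3,3-trimethylcyclohex-1-ene F10. Tsuji–Wacker oxidation (PdCl2, CuCl, O2, DMF/H2O) gives 4-(2,6,6-trimethylcyclohex-1-en-1-yl)butan-2-one F11. LiN(i-Pr)2 at −78 °C followed by ClP(O)(OEt)2 gives diethyl 4-(2,6,6-trimethylcyclohex-1-en-1-yl)but-1-en-2-yl phosphate F12, and further LiN(i-Pr)2 (2.2 equiv) eliminates it to the alkyne, rejoining the route at 10.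

**Further compounds**
F1 | step 8 | methyl (2E,5S)-2-(2-bromoethyl)-5-(furan-3-yl)-5-[(trimethylsilyl)oxy]pent-2-enoate | COC(=O)/C(CCBr)=C/C[C@H](O[Si](C)(C)C)c1ccoc1
F2 | step 8 | chloro[(1E)-2-methyl-4-(2,6,6-trimethylcyclohex-1-en-1-yl)but-1-en-1-yl]magnesium | CC1=C(CC/C(C)=C/[Mg]Cl)C(C)(C)CCC1
F3 | step 8 | methyl (2E,5S)-5-(furan-3-yl)-2-[(3E)-4-methyl-6-(2,6,6-trimethylcyclohex-1-en-1-yl)hex-3-en-1-yl]-5-[(trimethylsilyl)oxy]pent-2-enoate | CC1=C(CC/C(C)=C/CC/C(=C\C[C@H](O[Si](C)(C)C)c2ccoc2)C(=O)OC)C(C)(C)CCC1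
F4 | step 7 | dimethyl (2-oxooxolan-3-yl)phosphonate (racemic) | COP(=O)(OC)C1CCOC1=O
F5 | step 7 | methyl 4-bromo-2-(dimethoxyphosphoryl)butanoate (racemic) | COC(=O)C(CCBr)P(=O)(OC)OC
F6 | step 7 | methyl (5E)-2-(dimethoxyphosphoryl)-6-methyl-8-(2,6,6-trimethylcyclohex-1-en-1-yl)oct-5-enoate (racemic at C2) | COC(=O)C(CC/C=C(\C)CCC1=C(C)CCCC1(C)C)P(=O)(OC)OC
F7 | step 7 | tert-butyl{[(1S)-1-(furan-3-yl)but-3-en-1-yl]oxy}dimethylsilane | C=CC[C@H](O[Si](C)(C)C(C)(C)C)c1ccoc1
F8 | step 7 | (3S)-3-[(tert-butyldimethylsilyl)oxy]-3-(furan-3-yl)propanal | O=CC[C@H](O[Si](C)(C)C(C)(C)C)c1ccoc1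
F9 | step 7 | methyl (2E,5S)-5-[(tert-butyldimethylsilyl)oxy]-5-(furan-3-yl)-2-[(3E)-4-methyl-6-(2,6,6-trimethylcyclohex-1-en-1-yl)hex-3-en-1-yl]pent-2-enoate | CC1=C(CC/C(C)=C/CC/C(=C\C[C@H](O[Si](C)(C)C(C)(C)C)c2ccoc2)C(=O)OC)C(C)(C)CCC1
F10 | step 3 | 2-(but-3-en-1-yl)-1,3,3-trimethylcyclohex-1-ene | CC1=C(CCC=C)C(C)(C)CCC1
F11 | step 3 | 4-(2,6,6-trimethylcyclohex-1-en-1-yl)butan-2-one | CC1=C(CCC(C)=O)C(C)(C)CCC1
F12 | step 3 | diethyl 4-(2,6,6-trimethylcyclohex-1-en-1-yl)but-1-en-2-yl phosphate | CC1=C(CCC(=C)OP(=O)(OCC)OCC)C(C)(C)CCC1
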